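**Retrosynthetic overview**
1. Target ⇐ macrocyclic tert-butyl enoate 29 (ester reduction, senecioylation at C2, desilylation). The 11-membered ring is not closed at the allylic carbinol but at the trisubstituted C7=C8 alkene, by an intramolecular Horner–Wadsworth–Emmons reaction of 28.
2. 28 ⇐ vinyl iodide 18 + epoxy aldehyde 26, joined at C2–C3 by an intermolecular Nozaki–Hiyama–Kishi coupling in which the epoxide controls C2.
3. 18 ⇐ bold step: Eschenmoser–Tanabe fragmentation unzips a cyclopentenone epoxide into the alkyne (C3, C4) and CH2CHO (C6, C7) arms on quaternary C5, which is set by a d'Angelo Michael addition to 2-methylcyclopentanone; C3' comes from a CBS reduction.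
4. 26 ⇐ phosphonoacetate + acrolein (Michael), Still–Gennari (Z)-olefination, Sharpless epoxidation (C1, C11).
5. Ring order: oxirane first (step 12, acyclic fragment), 11-membered carbocycle last (step 16); the cyclopentane of the starting ketone is a temporary ring, cleaved in step 4.

Assumption: the phosphonate-bearing carbon of 21 and 23–28 is carried as a mixture of epimers (it becomes sp2 in step 16); locants C1–C11 and C1'–C5' in the Why lines are those of the target named as a 12-oxabicyclo[9.1.0]dodecane.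

**Step 1**
Reactants: 1 2-methylcyclopentanone; 2 (S)-1-phenylethylamine; 3 methyl acrylate
Product: 6 methyl 3-[(1R)-1-methyl-2-oxocyclopentyl]propanoate, via ketimine 4 (not isolated), via alkylated ketimine 5 (not isolated)
Conditions: 1 + 2, TsOH (cat.), toluene, reflux, Dean–Stark; then 3, THF, 40 °C, 3 d; then 20% aq. AcOH, rt
Reagents that add atoms: none
Why: d'Angelo deracemising Michael addition, in which the more substituted secondary enamine tautomer of 4 adds to the acrylate on the face anti to the phenyl group in an aza-ene-like transition state and so sets the quaternary carbon (future C5) as R in 6 (about 90% ee).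

**Step 2**
Reactants: 6 methyl 3-[(1R)-1-methyl-2-oxocyclopentyl]propanoate
Product: 7 methyl 3-[(1S)-1-methyl-2-oxocyclopent-3-en-1-yl]propanoate
Conditions: IBX (2-iodoxybenzoic acid, 2.2 equiv), DMSO, 70 °C
Reagents that add atoms: none
Why: IBX dehydrogenation of a ketone through its enol, regiochemically unambiguous because only one α-carbon carries hydrogens; the quaternary centre is untouched (the descriptor changes only through CIP priorities).

**Step 3**
Reactants: 7 methyl 3-[(1S)-1-methyl-2-oxocyclopent-3-en-1-yl]propanoate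
Product: 8 methyl 3-[(3S)-3-methyl-2-oxo-6-oxabicyclo[3.1.0]hexan-3-yl]propanoate (both epoxide diastereomers)
Conditions: 30% H2O2, NaOH (0.2 equiv), MeOH, 0 °C
Reagents that add atoms: hydrogen peroxide, OO
Why: Weitz–Scheffer nucleophilic epoxidation of the enone, which leaves the ester alone at 0 °C; the two new epoxide centres are irrelevant because both are destroyed in step 4.

**Step 4**
Reactants: 8 methyl 3-[(3S)-3-methyl-2-oxo-6-oxabicyclo[3.1.0]hexan-3-yl]propanoate
Product: 11 methyl (4S)-4-ethynyl-6,6-dimethoxy-4-methylhexanoate, via tosylhydrazone 9 (not isolated), via ynal 10 (not isolated)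
Conditions: TsNHNH2, CH2Cl2/AcOH 1:1, −20 °C to rt; then HC(OMe)3, MeOH, PPTS (pyridinium p-toluenesulfonate, cat.), rt
Reagents that add atoms: trimethyl orthoformate, COC(OC)OC
Why: Eschenmoser–Tanabe fragmentation, in which the epoxy tosylhydrazone opens, loses N2 and sulfinate and cleaves the Cα–Cβ bond to give the terminal alkyne (future C3, C4) and the aldehyde (future C7), masked at once as its dimethyl acetal; the quaternary centre is a spectator.

**Step 5**
Reactants: 11 methyl (4S)-4-ethynyl-6,6-dimethoxy-4-methylhexanoate; 12 isopropenylmagnesium bromide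
Product: 14 (6S)-6-ethynyl-8,8-dimethoxy-2,6-dimethyloct-1-en-3-one, via Weinreb amide 13 (not isolated)
Conditions: MeNH(OMe)·HCl, iPrMgCl (4.5 equiv), THF, −20 °C; then 12 (2.5 equiv), −20 to 0 °C; cold aq. NH4Cl
Reagents that add atoms: none
Why: one-pot Weinreb ketone synthesis (ester aminolysis by the magnesium amide, then Grignard addition to the amide), where the chelated tetrahedral intermediate stops the addition at the ketone and the acetylide formed from the alkyne is reprotonated on work-up.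

**Step 6**
Reactants: 14 (6S)-6-ethynyl-8,8-dimethoxy-2,6-dimethyloct-1-en-3-one
Product: 15 (3S,6S)-6-ethynyl-8,8-dimethoxy-2,6-dimethyloct-1-en-3-ol
Conditions: (R)-2-methyl-CBS-oxazaborolidine [(3aR)-1-methyl-3,3-diphenyltetrahydro-1H,3H-pyrrolo[1,2-c][1,3,2]oxazaborole, 20 mol %], catecholborane, toluene, −78 °C
Reagents that add atoms: none
Why: Corey–Bakshi–Shibata reduction in which the isopropenyl group is the large substituent, so the (R)-catalyst delivers hydride to give the (S)-carbinol (C3' of the target); catecholborane at −78 °C does not hydroborate the alkyne.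

**Step 7**
Reactants: 15 (3S,6S)-6-ethynyl-8,8-dimethoxy-2,6-dimethyloct-1-en-3-ol
Product: 16 tert-butyl{[(3S,6S)-6-ethynyl-8,8-dimethoxy-2,6-dimethyloct-1-en-3-yl]oxy}dimethylsilane
Conditions: TBSCl, imidazole, DMF, rt
Reagents that add atoms: tert-butyldimethylsilyl chloride, CC(C)(C)[Si](C)(C)Cl
Why: standard silylation of a secondary allylic alcohol, needed so that only the C2 hydroxyl is free for acylation in step 19.

**Step 8**
Reactants: 16 tert-butyl{[(3S,6S)-6-ethynyl-8,8-dimethoxy-2,6-dimethyloct-1-en-3-yl]oxy}dimethylsilane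
Product: 18 tert-butyl{[(3S,6S,7E)-6-(2,2-dimethoxyethyl)-8-iodo-2,6-dimethylocta-1,7-dien-3-yl]oxy}dimethylsilane, via alkenylzirconocene 17 (not isolated)
Conditions: Cp2Zr(H)Cl (1.3 equiv), THF, rt; then I2, 0 °C
Reagents that add atoms: iodine, [I][I]
Why: hydrozirconation–iodination, a syn addition of Zr–H that puts zirconium on the terminal alkyne carbon, followed by iodinolysis with retention to give only the (E)-vinyl iodide; the hindered isopropenyl group reacts much more slowly.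

**Step 9**
Reactants: 19 tert-butyl diethylphosphonoacetate; 20 acrolein
Product: 21 tert-butyl 2-(diethoxyphosphoryl)-5-oxopentanoate (racemic)
Conditions: KOtBu (5 mol %), tBuOH/THF, 0 °C, slow addition of 20
Reagents that add atoms: none
Why: base-catalysed Michael addition of the phosphonoacetate carbanion to acrolein, where catalytic base keeps conjugate addition (catalytic in base) ahead of Horner–Wadsworth–Emmons olefination (which consumes base).

**Step 10**
Reactants: 21 tert-butyl 2-(diethoxyphosphoryl)-5-oxopentanoate; 22 ethyl 2-[bis(2,2,2-trifluoroethoxy)phosphoryl]propanoate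
Product: 23 7-tert-butyl 1-ethyl (2Z)-6-(diethoxyphosphoryl)-2-methylhept-2-enedioate (C6 epimers)
Conditions: KN(SiMe3)2, 18-crown-6, THF, −78 °C
Reagents that add atoms: none
Why: Still–Gennari olefination, in which the electron-poor bis(trifluoroethyl) phosphonate under dissociating conditions gives the kinetic (Z)-trisubstituted enoate and so places the ester carbon (future C2) cis to the chain (future C10); the less acidic diethyl phosphonoacetate of 21 stays protonated.

**Step 11**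
Reactants: 23 7-tert-butyl 1-ethyl (2Z)-6-(diethoxyphosphoryl)-2-methylhept-2-enedioate
Product: 24 tert-butyl (5Z)-2-(diethoxyphosphoryl)-7-hydroxy-6-methylhept-5-enoate (C2 epimers)
Conditions: iBu2AlH (2.2 equiv), CH2Cl2, −78 °C
Reagents that add atoms: none
Why: chemoselective iBu2AlH ester reduction, where the unhindered conjugated ethyl ester is reduced to the allylic alcohol at −78 °C while the tert-butyl α-phosphono ester is too hindered to react; the alkene geometry is retained.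

**Step 12**
Reactants: 24 tert-butyl (5Z)-2-(diethoxyphosphoryl)-7-hydroxy-6-methylhept-5-enoate
Product: 25 tert-butyl 2-(diethoxyphosphoryl)-4-[(2S,3R)-3-(hydroxymethyl)-3-methyloxiran-2-yl]butanoate (C2 epimers)
Conditions: Ti(OiPr)4 (20 mol %), D-(−)-diethyl tartrate (24 mol %), tBuOOH, 4 Å MS, CH2Cl2, −20 °C
Reagents that add atoms: tert-butyl hydroperoxide, CC(C)(C)OO
Why: Sharpless asymmetric epoxidation, in which the D-(−)-tartrate titanium complex delivers oxygen to the face of the (Z)-allylic alcohol that gives the (2S,3R)-epoxy alcohol; this sets C1 and C11 of the target with the ring-cis epoxide geometry fixed by the (Z)-alkene.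

**Step 13**
Reactants: 25 tert-butyl 2-(diethoxyphosphoryl)-4-[(2S,3R)-3-(hydroxymethyl)-3-methyloxiran-2-yl]butanoate
Product: 26 tert-butyl 2-(diethoxyphosphoryl)-4-[(2S,3S)-3-formyl-3-methyloxiran-2-yl]butanoate (C2 epimers)
Conditions: Dess–Martin periodinane, NaHCO3, CH2Cl2, 0 °C to rt
Reagents that add atoms: none
Why: Dess–Martin oxidation under buffered conditions; the α-carbon is fully substituted, so the epoxy aldehyde cannot epimerise.

**Step 14**
Reactants: 18 tert-butyl{[(3S,6S,7E)-6-(2,2-dimethoxyethyl)-8-iodo-2,6-dimethylocta-1,7-dien-3-yl]oxy}dimethylsilane; 26 tert-butyl 2-(diethoxyphosphoryl)-4-[(2S,3S)-3-formyl-3-methyloxiran-2-yl]butanoate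
Product: 27 tert-butyl 4-{(2S,3R)-3-[(1R,2E,4S,7S)-7-{[tert-butyl(dimethyl)silyl]oxy}-4-(2,2-dimethoxyethyl)-1-hydroxy-4,8-dimethylnona-2,8-dien-1-yl]-3-methyloxiran-2-yl}-2-(diethoxyphosphoryl)butanoate
Conditions: 18 (1.3 equiv), CrCl2 (6 equiv), NiCl2 (2 mol %), DMSO, rt
Reagents that add atoms: none
Why: Nozaki–Hiyama–Kishi coupling, in which the alkenylchromium species adds to the epoxy aldehyde without chelation (Cornforth/Felkin–Anh: carbonyl anti to the epoxide C–O, attack opposite the epoxide C–C bond) to give the anti epoxy alcohol with C2 as R; the acidic phosphonoacetate, ester and acetal are tolerated, and the minor diastereomers from the about 90% ee fragments are removed by chromatography here.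

**Step 15**
Reactants: 27 tert-butyl 4-{(2S,3R)-3-[(1R,2E,4S,7S)-7-{[tert-butyl(dimethyl)silyl]oxy}-4-(2,2-dimethoxyethyl)-1-hydroxy-4,8-dimethylnona-2,8-dien-1-yl]-3-methyloxiran-2-yl}-2-(diethoxyphosphoryl)butanoate
Product: 28 tert-butyl 4-{(2S,3R)-3-[(1R,2E,4S,7S)-7-{[tert-butyl(dimethyl)silyl]oxy}-1-hydroxy-4,8-dimethyl-4-(2-oxoethyl)nona-2,8-dien-1-yl]-3-methyloxiran-2-yl}-2-(diethoxyphosphoryl)butanoate
Conditions: PPTS (cat.), acetone/H2O 10:1, 40 °C
Reagents that add atoms: water, O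
Why: mild acid-catalysed acetal hydrolysis (transacetalisation to acetone), which the secondary silyl ether, the tert-butyl ester and the epoxy alcohol survive at this acidity; the hydroxy aldehyde cannot form a lactol because that ring would hold the (E)-alkene.

**Step 16**
Reactants: 28 tert-butyl 4-{(2S,3R)-3-[(1R,2E,4S,7S)-7-{[tert-butyl(dimethyl)silyl]oxy}-1-hydroxy-4,8-dimethyl-4-(2-oxoethyl)nona-2,8-dien-1-yl]-3-methyloxiran-2-yl}-2-(diethoxyphosphoryl)butanoate
Product: 29 tert-butyl (1R,2R,3E,5S,7E,11S)-5-[(3S)-3-{[tert-butyl(dimethyl)silyl]oxy}-4-methylpent-4-en-1-yl]-2-hydroxy-1,5-dimethyl-12-oxabicyclo[9.1.0]dodeca-3,7-diene-8-carboxylate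
Conditions: LiCl (10 equiv), DBU (1,8-diazabicyclo[5.4.0]undec-7-ene, 5 equiv), MeCN, 0.002 M, syringe-pump addition, rt to 40 °C
Reagents that add atoms: none
Why: intramolecular Horner–Wadsworth–Emmons olefination under Masamune–Roush conditions at high dilution closes the 11-membered ring; the stabilised α-alkyl phosphonate gives the enoate with the ester trans to C6, which is also the less strained geometry (ring carbons cis), and the chain is pre-organised by the (E)-alkene, the cis-epoxide and the quaternary carbon.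

**Step 17**
Reactants: 29 tert-butyl (1R,2R,3E,5S,7E,11S)-5-[(3S)-3-{[tert-butyl(dimethyl)silyl]oxy}-4-methylpent-4-en-1-yl]-2-hydroxy-1,5-dimethyl-12-oxabicyclo[9.1.0]dodeca-3,7-diene-8-carboxylate
Product: 30 (1R,2R,3E,5S,7E,11S)-5-[(3S)-3-{[tert-butyl(dimethyl)silyl]oxy}-4-methylpent-4-en-1-yl]-8-(hydroxymethyl)-1,5-dimethyl-12-oxabicyclo[9.1.0]dodeca-3,7-dien-2-ol
Conditions: iBu2AlH (4 equiv), CH2Cl2, −78 to −40 °C
Reagents that add atoms: none
Why: iBu2AlH 1,2-reduction of the conjugated ester to the allylic alcohol, done before the senecioate is present; at low temperature it is much faster than hydride opening of the epoxy alcohol.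

**Step 18**
Reactants: 30 (1R,2R,3E,5S,7E,11S)-5-[(3S)-3-{[tert-butyl(dimethyl)silyl]oxy}-4-methylpent-4-en-1-yl]-8-(hydroxymethyl)-1,5-dimethyl-12-oxabicyclo[9.1.0]dodeca-3,7-dien-2-ol
Product: 31 (1R,2R,3E,5S,7E,11S)-5-[(3S)-3-{[tert-butyl(dimethyl)silyl]oxy}-4-methylpent-4-en-1-yl]-8-({[tert-butyl(dimethyl)silyl]oxy}methyl)-1,5-dimethyl-12-oxabicyclo[9.1.0]dodeca-3,7-dien-2-ol
Conditions: TBSCl (1.1 equiv), imidazole, CH2Cl2, 0 °C
Reagents that add atoms: tert-butyldimethylsilyl chloride, CC(C)(C)[Si](C)(C)Cl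
Why: selective silylation of the primary allylic alcohol over the secondary C2 hydroxyl, which is flanked by the fully substituted epoxide carbon.

**Step 19**
Reactants: 31 (1R,2R,3E,5S,7E,11S)-5-[(3S)-3-{[tert-butyl(dimethyl)silyl]oxy}-4-methylpent-4-en-1-yl]-8-({[tert-butyl(dimethyl)silyl]oxy}methyl)-1,5-dimethyl-12-oxabicyclo[9.1.0]dodeca-3,7-dien-2-ol; 32 3-methylbut-2-enoyl chloride
Product: 33 (1S,2R,3E,5S,7E,11S)-5-[(3S)-3-{[tert-butyl(dimethyl)silyl]oxy}-4-methylpent-4-en-1-yl]-8-({[tert-butyl(dimethyl)silyl]oxy}methyl)-1,5-dimethyl-12-oxabicyclo[9.1.0]dodeca-3,7-dien-2-yl 3-methylbut-2-enoate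
Conditions: 32 (3 equiv), DMAP (4-dimethylaminopyridine), pyridine, CH2Cl2, 0 °C to rt
Reagents that add atoms: none
Why: DMAP-catalysed acylation of the only free hydroxyl, with pyridine in place of a stronger amine base to avoid the vinylketene path to the deconjugated ester; C2 keeps its configuration (the C1 descriptor changes only through CIP priorities).

**Step 20**
Reactants: 33 (1S,2R,3E,5S,7E,11S)-5-[(3S)-3-{[tert-butyl(dimethyl)silyl]oxy}-4-methylpent-4-en-1-yl]-8-({[tert-butyl(dimethyl)silyl]oxy}methyl)-1,5-dimethyl-12-oxabicyclo[9.1.0]dodeca-3,7-dien-2-yl 3-methylbut-2-enoate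
Product: 34 (1S,2R,3E,5S,7E,11S)-8-(hydroxymethyl)-5-[(3S)-3-hydroxy-4-methylpent-4-en-1-yl]-1,5-dimethyl-12-oxabicyclo[9.1.0]dodeca-3,7-dien-2-yl 3-methylbut-2-enoate
Conditions: Bu4NF (3 equiv), AcOH (3 equiv), THF, 0 °C to rt
Reagents that add atoms: none
Why: fluoride desilylation of both silyl ethers, buffered with acetic acid so that the senecioate and the epoxide are not attacked.

**Compound list**
1 | 2-methylcyclopentanone (racemic) | CC1CCCC1=O | starting material
2 | (S)-1-phenylethylamine | C[C@H](N)c1ccccc1 | starting material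
3 | methyl acrylate | C=CC(=O)OC | starting material
4 | 2-methyl-N-[(1S)-1-phenylethyl]cyclopentan-1-imine | CC1CCCC1=N[C@@H](C)c2ccccc2 | intermediate (not isolated)
5 | methyl 3-[(1R)-1-methyl-2-{[(1S)-1-phenylethyl]imino}cyclopentyl]propanoate | COC(=O)CC[C@@]1(C)CCCC1=N[C@@H](C)c2ccccc2 | intermediate (not isolated)
6 | methyl 3-[(1R)-1-methyl-2-oxocyclopentyl]propanoate | COC(=O)CC[C@@]1(C)CCCC1=O | intermediate
7 | methyl 3-[(1S)-1-methyl-2-oxocyclopent-3-en-1-yl]propanoate | COC(=O)CC[C@@]1(C)CC=CC1=O | intermediate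
8 | methyl 3-[(3S)-3-methyl-2-oxo-6-oxabicyclo[3.1.0]hexan-3-yl]propanoate (epoxide diastereomers) | COC(=O)CC[C@@]1(C)CC2OC2C1=O | intermediate
9 | methyl 3-[(3S)-3-methyl-2-[2-(4-methylbenzenesulfonyl)hydrazinylidene]-6-oxabicyclo[3.1.0]hexan-3-yl]propanoate | COC(=O)CC[C@@]1(C)CC2OC2C1=NNS(=O)(=O)c3ccc(C)cc3 | intermediate (not isolated)
10 | methyl (4S)-4-ethynyl-4-methyl-6-oxohexanoate | COC(=O)CC[C@@](C#C)(C)CC=O | intermediate (not isolated)
11 | methyl (4S)-4-ethynyl-6,6-dimethoxy-4-methylhexanoate | COC(=O)CC[C@@](C#C)(C)CC(OC)OC | intermediate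
12 | isopropenylmagnesium bromide | C=C(C)[Mg]Br | starting material
13 | (4S)-4-ethynyl-N,6,6-trimethoxy-N,4-dimethylhexanamide | CON(C)C(=O)CC[C@@](C#C)(C)CC(OC)OC | intermediate (not isolated)
14 | (6S)-6-ethynyl-8,8-dimethoxy-2,6-dimethyloct-1-en-3-one | C=C(C)C(=O)CC[C@@](C#C)(C)CC(OC)OC | intermediate
15 | (3S,6S)-6-ethynyl-8,8-dimethoxy-2,6-dimethyloct-1-en-3-ol | C=C(C)[C@@H](O)CC[C@@](C#C)(C)CC(OC)OC | intermediate
16 | tert-butyl{[(3S,6S)-6-ethynyl-8,8-dimethoxy-2,6-dimethyloct-1-en-3-yl]oxy}dimethylsilane | C=C(C)[C@@H](O[Si](C)(C)C(C)(C)C)CC[C@@](C#C)(C)CC(OC)OC | intermediate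
17 | chlorobis(cyclopentadienyl){(1E,3S,6S)-6-{[tert-butyl(dimethyl)silyl]oxy}-3-(2,2-dimethoxyethyl)-3,7-dimethylocta-1,7-dien-1-yl}zirconium | C=C(C)[C@@H](O[Si](C)(C)C(C)(C)C)CC[C@@](/C=C/[Zr](Cl)(C1C=CC=C1)C2C=CC=C2)(C)CC(OC)OC | intermediate (not isolated)
18 | tert-butyl{[(3S,6S,7E)-6-(2,2-dimethoxyethyl)-8-iodo-2,6-dimethylocta-1,7-dien-3-yl]oxy}dimethylsilane | C=C(C)[C@@H](O[Si](C)(C)C(C)(C)C)CC[C@@](/C=C/I)(C)CC(OC)OC | intermediate
19 | tert-butyl diethylphosphonoacetate | CCOP(=O)(OCC)CC(=O)OC(C)(C)C | starting material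
20 | acrolein | C=CC=O | starting material
21 | tert-butyl 2-(diethoxyphosphoryl)-5-oxopentanoate (racemic) | CCOP(=O)(OCC)C(CCC=O)C(=O)OC(C)(C)C | intermediate
22 | ethyl 2-[bis(2,2,2-trifluoroethoxy)phosphoryl]propanoate | CCOC(=O)C(C)P(=O)(OCC(F)(F)F)OCC(F)(F)F | starting material
23 | 7-tert-butyl 1-ethyl (2Z)-6-(diethoxyphosphoryl)-2-methylhept-2-enedioate | CCOC(=O)/C(C)=C\CCC(P(=O)(OCC)OCC)C(=O)OC(C)(C)C | intermediate
24 | tert-butyl (5Z)-2-(diethoxyphosphoryl)-7-hydroxy-6-methylhept-5-enoate | OC/C(C)=C\CCC(P(=O)(OCC)OCC)C(=O)OC(C)(C)C | intermediate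
25 | tert-butyl 2-(diethoxyphosphoryl)-4-[(2S,3R)-3-(hydroxymethyl)-3-methyloxiran-2-yl]butanoate | OC[C@@]1(C)O[C@H]1CCC(P(=O)(OCC)OCC)C(=O)OC(C)(C)C | intermediate
26 | tert-butyl 2-(diethoxyphosphoryl)-4-[(2S,3S)-3-formyl-3-methyloxiran-2-yl]butanoate | O=C[C@@]1(C)O[C@H]1CCC(P(=O)(OCC)OCC)C(=O)OC(C)(C)C | intermediate
27 | tert-butyl 4-{(2S,3R)-3-[(1R,2E,4S,7S)-7-{[tert-butyl(dimethyl)silyl]oxy}-4-(2,2-dimethoxyethyl)-1-hydroxy-4,8-dimethylnona-2,8-dien-1-yl]-3-methyloxiran-2-yl}-2-(diethoxyphosphoryl)butanoate | C=C(C)[C@@H](O[Si](C)(C)C(C)(C)C)CC[C@@](/C=C/[C@@H](O)[C@@]1(C)O[C@H]1CCC(P(=O)(OCC)OCC)C(=O)OC(C)(C)C)(C)CC(OC)OC | intermediate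
28 | tert-butyl 4-{(2S,3R)-3-[(1R,2E,4S,7S)-7-{[tert-butyl(dimethyl)silyl]oxy}-1-hydroxy-4,8-dimethyl-4-(2-oxoethyl)nona-2,8-dien-1-yl]-3-methyloxiran-2-yl}-2-(diethoxyphosphoryl)butanoate | C=C(C)[C@@H](O[Si](C)(C)C(C)(C)C)CC[C@@](/C=C/[C@@H](O)[C@@]1(C)O[C@H]1CCC(P(=O)(OCC)OCC)C(=O)OC(C)(C)C)(C)CC=O | intermediate
29 | tert-butyl (1R,2R,3E,5S,7E,11S)-5-[(3S)-3-{[tert-butyl(dimethyl)silyl]oxy}-4-methylpent-4-en-1-yl]-2-hydroxy-1,5-dimethyl-12-oxabicyclo[9.1.0]dodeca-3,7-diene-8-carboxylate | C=C(C)[C@@H](O[Si](C)(C)C(C)(C)C)CC[C@]1(C)/C=C/[C@@H](O)[C@@]2(C)O[C@H]2CC/C(C(=O)OC(C)(C)C)=C\C1 | intermediate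
30 | (1R,2R,3E,5S,7E,11S)-5-[(3S)-3-{[tert-butyl(dimethyl)silyl]oxy}-4-methylpent-4-en-1-yl]-8-(hydroxymethyl)-1,5-dimethyl-12-oxabicyclo[9.1.0]dodeca-3,7-dien-2-ol | C=C(C)[C@@H](O[Si](C)(C)C(C)(C)C)CC[C@]1(C)/C=C/[C@@H](O)[C@@]2(C)O[C@H]2CC/C(CO)=C\C1 | intermediate
31 | (1R,2R,3E,5S,7E,11S)-5-[(3S)-3-{[tert-butyl(dimethyl)silyl]oxy}-4-methylpent-4-en-1-yl]-8-({[tert-butyl(dimethyl)silyl]oxy}methyl)-1,5-dimethyl-12-oxabicyclo[9.1.0]dodeca-3,7-dien-2-ol | C=C(C)[C@@H](O[Si](C)(C)C(C)(C)C)CC[C@]1(C)/C=C/[C@@H](O)[C@@]2(C)O[C@H]2CC/C(CO[Si](C)(C)C(C)(C)C)=C\C1 | intermediate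
32 | 3-methylbut-2-enoyl chloride | CC(C)=CC(=O)Cl | starting material
33 | (1S,2R,3E,5S,7E,11S)-5-[(3S)-3-{[tert-butyl(dimethyl)silyl]oxy}-4-methylpent-4-en-1-yl]-8-({[tert-butyl(dimethyl)silyl]oxy}methyl)-1,5-dimethyl-12-oxabicyclo[9.1.0]dodeca-3,7-dien-2-yl 3-methylbut-2-enoate | C=C(C)[C@@H](O[Si](C)(C)C(C)(C)C)CC[C@]1(C)/C=C/[C@@H](OC(=O)C=C(C)C)[C@@]2(C)O[C@H]2CC/C(CO[Si](C)(C)C(C)(C)C)=C\C1 | intermediate
34 | (1S,2R,3E,5S,7E,11S)-8-(hydroxymethyl)-5-[(3S)-3-hydroxy-4-methylpent-4-en-1-yl]-1,5-dimethyl-12-oxabicyclo[9.1.0]dodeca-3,7-dien-2-yl 3-methylbut-2-enoate | C=C(C)[C@@H](O)CC[C@]1(C)/C=C/[C@@H](OC(=O)C=C(C)C)[C@@]2(C)O[C@H]2CC/C(CO)=C\C1 | target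

**Step count and risks**
Total step count: 20. Longest linear sequence: 15 steps (steps 1–8, then 14–20); the second branch (steps 9–13) is 5 steps.

The three steps most likely to fail:

Step 4 (Eschenmoser–Tanabe fragmentation). The ketone is flanked by a quaternary carbon, so hydrazone formation may be too slow to compete with decomposition of the epoxide. The fallback sets out from enone 7 and comes back to the route at acetal 11; it cuts the ring by oxidation instead of fragmentation. Luche reduction of 7 (NaBH4, CeCl3, MeOH) gives methyl 3-[(1S)-2-hydroxy-1-methylcyclopent-3-en-1-yl]propanoate F1. Ozonolysis with NaBH4 work-up gives methyl (4S)-4-(1,2-dihydroxyethyl)-6-hydroxy-4-methylhexanoate F2. NaIO4 cleaves the diol, and the hydroxy aldehyde closes to the lactol methyl 3-[(3S)-2-hydroxy-3-methyloxolan-3-yl]propanoate F3. Ohira–Bestmann alkynylation of the lactol (dimethyl (1-diazo-2-oxopropyl)phosphonate, K2CO3, MeOH) gives methyl (4S)-4-ethynyl-6-hydroxy-4-methylhexanoate F4. Dess–Martin oxidation of F4 gives ynal 10, which is acetalised as in the second stage of step 4 to give 11.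

Step 14 (configuration at C2). The facial bias of an α-methyl epoxy aldehyde is modest and the 2R:2S ratio may be low. The fallback sets out from 18 and 26 and comes back at 27; it sets C2 by hydride delivery to a ketone instead of by C–C bond formation. The coupling is run as in step 14 without regard to selectivity. The mixture of 27 and its C2-epimeric alcohol F5 is oxidised with Dess–Martin periodinane to the epoxy enone F6. Reduction of F6 with Zn(BH4)2 (Et2O, −20 °C), with zinc chelated between the ketone and the epoxide oxygen, is a known anti-selective reduction of epoxy ketones and returns 27.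

Step 16 (ring closure). An 11-membered ring and a hindered α-branched tert-butyl phosphonate may give oligomers instead of 29.

**Further compounds**
F1 | step 4 | methyl 3-[(1S)-2-hydroxy-1-methylcyclopent-3-en-1-yl]propanoate (carbinol epimers) | COC(=O)CC[C@@]1(C)CC=CC1O
F2 | step 4 | methyl (4S)-4-(1,2-dihydroxyethyl)-6-hydroxy-4-methylhexanoate (carbinol epimers) | COC(=O)CC[C@@](C(O)CO)(C)CCO
F3 | step 4 | methyl 3-[(3S)-2-hydroxy-3-methyloxolan-3-yl]propanoate (anomers) | COC(=O)CC[C@@]1(C)CCOC1O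
F4 | step 4 | methyl (4S)-4-ethynyl-6-hydroxy-4-methylhexanoate | COC(=O)CC[C@@](C#C)(C)CCO
F5 | step 14 | tert-butyl 4-{(2S,3R)-3-[(1S,2E,4S,7S)-7-{[tert-butyl(dimethyl)silyl]oxy}-4-(2,2-dimethoxyethyl)-1-hydroxy-4,8-dimethylnona-2,8-dien-1-yl]-3-methyloxiran-2-yl}-2-(diethoxyphosphoryl)butanoate | C=C(C)[C@@H](O[Si](C)(C)C(C)(C)C)CC[C@@](/C=C/[C@H](O)[C@@]1(C)O[C@H]1CCC(P(=O)(OCC)OCC)C(=O)OC(C)(C)C)(C)CC(OC)OC
F6 | step 14 | tert-butyl 4-{(2S,3S)-3-[(2E,4S,7S)-7-{[tert-butyl(dimethyl)silyl]oxy}-4-(2,2-dimethoxyethyl)-4,8-dimethylnona-2,8-dienoyl]-3-methyloxiran-2-yl}-2-(diethoxyphosphoryl)butanoate | C=C(C)[C@@H](O[Si](C)(C)C(C)(C)C)CC[C@@](/C=C/C(=O)[C@@]1(C)O[C@H]1CCC(P(=O)(OCC)OCC)C(=O)OC(C)(C)C)(C)CC(OC)OC
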